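**Retrosynthetic overview**
1. Locants: ring A (cyclopentane) = C1 (quaternary, CH3), C2H2, C3H2, C4 (tertiary carbinol, isopropyl), C5 (ring-fusion CH). Ring B (cycloheptene) = C1, C5, C6 (acyloxy), C7, C8(CH3)=C9, C10.
2. Endgame: the C6 veratrate is cut to the 4,6-diol and 3,4-dimethoxybenzoyl chloride. Ring B is opened at C8=C9 (ring-closing metathesis), and the C4–isopropyl bond is cut back to a ring A cyclopentanone.
3. Enabling feature: C4 carries the only heteroatom of ring A, lies across C5 from the quaternary C1, and is flanked by the bare C2H2–C3H2 unit. O=C4–C5–C1–C2–C3 is therefore the retron of a 4-pentenal hydroacylation (C3–C4), and O=C4–C5–C1–C2=C3 is that of a Claisen rearrangement (C5–C1). The future C4 oxygen serves as a temporary O–C3 tether, so ring A is a traceless formal (3+2) union of the allyl unit C1–C2–C3 with the enol ether unit C4=C5.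
4. The acyclic allyl vinyl ether comes from a copper-catalysed C–O coupling. One partner is an (E)-vinyl iodide (C4–C8, with C6 set by asymmetric methallylboration). The other is (E)-3-methylhexa-2,5-dien-1-ol (C1–C3, C9, C10, from carboalumination).
5. Ring order: ring A first (step 7), ring B second (step 9). Stereochemical relay: C6 directs C5 and C1 in one event, and these then direct C4.

Key step: step 7

Remark: compounds 1, 5 and 18 and all reagents are taken as commercially available, and the target is read as the natural-series (3R,3aS,4S,8aR) jaeschkeanadiol 6-veratrate.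

**Step 1**
Reactants: 1 pent-1-en-4-yne
Product: 4 (E)-3-methylhexa-2,5-dien-1-ol, via alkenyldimethylalane 2 (not isolated), via lithium alkenylalanate 3 (not isolated)
Conditions: Me3Al, Cp2ZrCl2 (0.25 equiv), CH2Cl2, 0 °C → rt, excess Me3Al removed in vacuo; n-BuLi, hexane–THF, −78 → 0 °C; (CH2O)n, rt; 3 M HCl
Reagents that add atoms: trimethylaluminium, C[Al](C)C; paraformaldehyde (reacts as formaldehyde), C=O
Why: The zirconium-catalysed Negishi carboalumination adds CH3 and Al syn across the terminal alkyne only, with Al on the terminal carbon, and the derived alanate is hydroxymethylated with retention, which fixes the E geometry without forming a stereocentre.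

**Step 2**
Reactants: 5 3-(trimethylsilyl)prop-2-ynal
Product: 7 (S)-5-methyl-1-(trimethylsilyl)hex-5-en-1-yn-3-ol, via diisopinocampheylborinate 6 (not isolated)
Conditions: (−)-Ipc2BOMe, CH2=C(CH3)CH2MgCl, Et2O, 0 °C → rt; 5, −78 °C; 3 M NaOH, 30% H2O2, 0 °C → rt
Reagents that add atoms: 2-methylallylmagnesium chloride, CC(=C)C[Mg]Cl
Why: In this Brown asymmetric allylboration the methallylborane made from the (+)-α-pinene-derived borinate should add through a closed chair transition state to the Si face of the ynal and so set C6 as S.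

**Step 3**
Reactants: 7 (S)-5-methyl-1-(trimethylsilyl)hex-5-en-1-yn-3-ol
Product: 8 (S)-5-methylhex-5-en-1-yn-3-ol
Conditions: K2CO3 (0.2 equiv), MeOH, rt
Reagents that add atoms: none
Why: Base-catalysed methanolysis (protodesilylation) cleaves only the alkynyl C–Si bond and leaves the carbinol centre untouched.

**Step 4**
Reactants: 8 (S)-5-methylhex-5-en-1-yn-3-ol
Product: 9 tert-butyl(dimethyl){[(3S)-5-methylhex-5-en-1-yn-3-yl]oxy}silane
Conditions: TBSCl, imidazole, DMF, rt
Reagents that add atoms: tert-butyldimethylsilyl chloride, CC(C)(C)[Si](C)(C)Cl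
Why: Imidazole-promoted silylation masks the C6 hydroxyl as a bulky ether that survives base, heat, rhodium and organocerium and later serves as the stereodirecting group.

**Step 5**
Reactants: 9 tert-butyl(dimethyl){[(3S)-5-methylhex-5-en-1-yn-3-yl]oxy}silane
Product: 11 tert-butyl{[(1E,3S)-1-iodo-5-methylhexa-1,5-dien-3-yl]oxy}dimethylsilane, via alkenylzirconocene chloride 10 (not isolated)
Conditions: Cp2Zr(H)Cl (1.2 equiv), THF, 0 °C → rt, dark; I2, 0 °C
Reagents that add atoms: iodine, [I][I]
Why: Hydrozirconation is a syn addition that places Zr on the terminal carbon and is much faster for a terminal alkyne than for the 1,1-disubstituted alkene, and iodinolysis with retention gives the E iodide.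

**Step 6**
Reactants: 11 tert-butyl{[(1E,3S)-1-iodo-5-methylhexa-1,5-dien-3-yl]oxy}dimethylsilane; 4 (E)-3-methylhexa-2,5-dien-1-ol
Product: 12 tert-butyl(dimethyl){[(1E,3S)-5-methyl-1-{[(2E)-3-methylhexa-2,5-dien-1-yl]oxy}hexa-1,5-dien-3-yl]oxy}silane
Conditions: CuI (10 mol %), 3,4,7,8-tetramethyl-1,10-phenanthroline (20 mol %), Cs2CO3 (1.5 equiv), toluene, 80 °C
Reagents that add atoms: none
Why: The Ullmann-type copper-catalysed C–O coupling of a vinyl iodide with a primary allylic alcohol proceeds with retention of the E geometry, and 80 °C lies below the temperature at which the product rearranges at a useful rate, so no stereocentre is touched.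

**Step 7**
Reactants: 12 tert-butyl(dimethyl){[(1E,3S)-5-methyl-1-{[(2E)-3-methylhexa-2,5-dien-1-yl]oxy}hexa-1,5-dien-3-yl]oxy}silane
Product: 14 (2S,3R)-2-[(1S)-1-(tert-butyldimethylsilyloxy)-3-methylbut-3-en-1-yl]-3-methyl-3-(prop-2-en-1-yl)cyclopentan-1-one, via Claisen aldehyde 13 (not isolated)
Conditions: [RhCl(cod)]2 (2.5 mol %), dppe (5 mol %), degassed toluene (0.05 M), 130 °C, sealed tube
Reagents that add atoms: none
Why: Heat drives the [3,3]-sigmatropic Claisen shift of the allyl vinyl ether through a chair transition state, which forms C5–C1, breaks the temporary O–C3 tether and unveils the 4-pentenal 13; monovalent rhodium then inserts into the formyl C–H bond, the hydride is delivered to C2 of the vinyl group, and reductive elimination from the six-membered acyl-rhodacycle forms C3–C4. The closest known reaction type is the one-pot Claisen rearrangement/intramolecular hydroacylation of allyl vinyl ethers to cyclopentanones, itself built on the rhodium-catalysed cyclisation of 4-pentenals. Ring A is the only ring closed, in a formal 5-endo-trig mode that is feasible because the bond is made by reductive elimination within the rhodacycle and not by direct attack on the alkene. C5 is controlled by the C6 stereocentre: both low-energy rotamers about C5–C6 (silyloxy group anti to the incoming carbon with H inside, or C7 anti with the silyloxy group inside) expose the same face of the E enol ether and lead to the 5,6-anti array. C1 is relayed from C5 by the chair, in which the E enol ether and the E trisubstituted alkene place the C6 chain and the allyl arm equatorial and hence trans on ring A, with the CH3 group cis to the C6 chain. The step needs chemoselectivity among three C=C bonds and configurational integrity at C5: only the vinyl group on C1 can reach a six-membered rhodacycle through a primary alkyl–rhodium bond, and the capture of 13 as it forms should keep this β-silyloxy aldehyde from epimerisation, β-elimination and Cope rearrangement.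

**Step 8**
Reactants: 14 (2S,3R)-2-[(1S)-1-(tert-butyldimethylsilyloxy)-3-methylbut-3-en-1-yl]-3-methyl-3-(prop-2-en-1-yl)cyclopentan-1-one
Product: 15 (1R,2S,3R)-2-[(1S)-1-(tert-butyldimethylsilyloxy)-3-methylbut-3-en-1-yl]-3-methyl-1-(propan-2-yl)-3-(prop-2-en-1-yl)cyclopentan-1-ol
Conditions: anhydrous CeCl3 (2 equiv), i-PrMgCl (2 equiv), THF, −78 → 0 °C; sat. aq. NH4Cl
Reagents that add atoms: isopropylmagnesium chloride, CC(C)[Mg]Cl
Why: The organocerium 1,2-addition is weakly basic, which should suppress enolisation, β-elimination and hydride transfer, and the reagent should attack the ring A carbonyl from the face opposite the adjacent C5 side chain and the C1 methyl group, setting C4 as R with OH cis to the side chain.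

**Step 9**
Reactants: 15 (1R,2S,3R)-2-[(1S)-1-(tert-butyldimethylsilyloxy)-3-methylbut-3-en-1-yl]-3-methyl-1-(propan-2-yl)-3-(prop-2-en-1-yl)cyclopentan-1-ol
Product: 16 (3R,3aS,4S,8aR)-4-(tert-butyldimethylsilyloxy)-6,8a-dimethyl-3-(propan-2-yl)-1,2,3,3a,4,5,8,8a-octahydroazulen-3-ol
Conditions: second-generation Grubbs catalyst (5 mol %), CH2Cl2 (0.003 M), 40 °C
Reagents that add atoms: none
Why: Ring-closing metathesis starts at the monosubstituted allyl arm and closes on the 1,1-disubstituted methallyl arm to the trisubstituted C8=C9 bond, a seven-membered closure that the trans-1,2 arrangement of the arms on ring A turns into the trans-fused hydroazulene without touching a stereocentre.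

**Step 10**
Reactants: 16 (3R,3aS,4S,8aR)-4-(tert-butyldimethylsilyloxy)-6,8a-dimethyl-3-(propan-2-yl)-1,2,3,3a,4,5,8,8a-octahydroazulen-3-ol
Product: 17 jaeschkeanadiol, (3R,3aS,4S,8aR)-6,8a-dimethyl-3-(propan-2-yl)-1,2,3,3a,4,5,8,8a-octahydroazulene-3,4-diol
Conditions: TBAF, THF, rt → 45 °C
Reagents that add atoms: none
Why: Fluoride-mediated desilylation frees the C6 hydroxyl under conditions that leave the tertiary alcohol and the trisubstituted alkene alone.

**Step 11**
Reactants: 17 jaeschkeanadiol; 18 3,4-dimethoxybenzoyl chloride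
Product: 19 (3R,3aS,4S,8aR)-3-hydroxy-6,8a-dimethyl-3-(propan-2-yl)-1,2,3,3a,4,5,8,8a-octahydroazulen-4-yl 3,4-dimethoxybenzoate
Conditions: Et3N, DMAP (cat.), CH2Cl2, 0 °C → rt
Reagents that add atoms: none
Why: DMAP-catalysed acylation should take place only at the secondary C6 hydroxyl, because the tertiary C4 hydroxyl flanked by the isopropyl group is inert under these conditions.

**Compound list**
1 | pent-1-en-4-yne | C#CCC=C | starting material
2 | (E)-dimethyl(2-methylpenta-1,4-dien-1-yl)aluminium | C[Al](C)/C=C(\C)CC=C | intermediate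
3 | lithium (E)-butyl(dimethyl)(2-methylpenta-1,4-dien-1-yl)aluminate | [Li+].CCCC[Al-](C)(C)/C=C(\C)CC=C | intermediate
4 | (E)-3-methylhexa-2,5-dien-1-ol | OC/C=C(\C)CC=C | intermediate
5 | 3-(trimethylsilyl)prop-2-ynal | C[Si](C)(C)C#CC=O | starting material
6 | (S)-5-methyl-1-(trimethylsilyl)hex-5-en-1-yn-3-yl diisopinocampheylborinate | O([C@@H](CC(C)=C)C#C[Si](C)(C)C)B([C@@H]1C[C@@H]2C[C@H]([C@H]1C)C2(C)C)[C@@H]1C[C@@H]2C[C@H]([C@H]1C)C2(C)C | intermediate
7 | (S)-5-methyl-1-(trimethylsilyl)hex-5-en-1-yn-3-ol | O[C@@H](CC(C)=C)C#C[Si](C)(C)C | intermediate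
8 | (S)-5-methylhex-5-en-1-yn-3-ol | O[C@@H](CC(C)=C)C#C | intermediate
9 | tert-butyl(dimethyl){[(3S)-5-methylhex-5-en-1-yn-3-yl]oxy}silane | CC(C)(C)[Si](C)(C)O[C@@H](CC(C)=C)C#C | intermediate
10 | chlorobis(cyclopentadienyl)[(1E,3S)-3-(tert-butyldimethylsilyloxy)-5-methylhexa-1,5-dien-1-yl]zirconium | CC(C)(C)[Si](C)(C)O[C@@H](CC(C)=C)/C=C/[Zr](Cl)(C1C=CC=C1)C1C=CC=C1 | intermediate
11 | tert-butyl{[(1E,3S)-1-iodo-5-methylhexa-1,5-dien-3-yl]oxy}dimethylsilane | CC(C)(C)[Si](C)(C)O[C@@H](CC(C)=C)/C=C/I | intermediate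
12 | tert-butyl(dimethyl){[(1E,3S)-5-methyl-1-{[(2E)-3-methylhexa-2,5-dien-1-yl]oxy}hexa-1,5-dien-3-yl]oxy}silane | CC(C)(C)[Si](C)(C)O[C@@H](CC(C)=C)/C=C/OC/C=C(\C)CC=C | intermediate
13 | (2S,3S)-2-[(1S)-1-(tert-butyldimethylsilyloxy)-3-methylbut-3-en-1-yl]-3-ethenyl-3-methylhex-5-enal | CC(C)(C)[Si](C)(C)O[C@@H](CC(C)=C)[C@@H](C=O)[C@@](C)(CC=C)C=C | intermediate
14 | (2S,3R)-2-[(1S)-1-(tert-butyldimethylsilyloxy)-3-methylbut-3-en-1-yl]-3-methyl-3-(prop-2-en-1-yl)cyclopentan-1-one | CC(C)(C)[Si](C)(C)O[C@@H](CC(C)=C)[C@@H]1[C@@](C)(CC=C)CCC1=O | intermediate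
15 | (1R,2S,3R)-2-[(1S)-1-(tert-butyldimethylsilyloxy)-3-methylbut-3-en-1-yl]-3-methyl-1-(propan-2-yl)-3-(prop-2-en-1-yl)cyclopentan-1-ol | CC(C)(C)[Si](C)(C)O[C@@H](CC(C)=C)[C@@H]1[C@@](C)(CC=C)CC[C@@]1(O)C(C)C | intermediate
16 | (3R,3aS,4S,8aR)-4-(tert-butyldimethylsilyloxy)-6,8a-dimethyl-3-(propan-2-yl)-1,2,3,3a,4,5,8,8a-octahydroazulen-3-ol | CC(C)(C)[Si](C)(C)O[C@H]2CC(C)=CC[C@@]3(C)CC[C@@](O)(C(C)C)[C@H]23 | intermediate
17 | jaeschkeanadiol, (3R,3aS,4S,8aR)-6,8a-dimethyl-3-(propan-2-yl)-1,2,3,3a,4,5,8,8a-octahydroazulene-3,4-diol | O[C@H]2CC(C)=CC[C@@]3(C)CC[C@@](O)(C(C)C)[C@H]23 | intermediate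
18 | 3,4-dimethoxybenzoyl chloride | COc1ccc(C(=O)Cl)cc1OC | starting material
19 | (3R,3aS,4S,8aR)-3-hydroxy-6,8a-dimethyl-3-(propan-2-yl)-1,2,3,3a,4,5,8,8a-octahydroazulen-4-yl 3,4-dimethoxybenzoate | COc1ccc(C(=O)O[C@H]2CC(C)=CC[C@@]3(C)CC[C@@](O)(C(C)C)[C@H]23)cc1OC | target

Total step count: 11. Longest linear sequence: 10 steps (steps 2 to 11, from 5).

**Steps most likely to fail**

**Step 7.**
- What may go wrong:
  - The faces of the enol ether may be discriminated too weakly at 130 °C.
  - Rhodium hydride species may shift the skipped and terminal double bonds or decarbonylate the aldehyde at the temperature the sigmatropic step needs.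
- The fallback sets out from 9 (with 4 as partner) and comes back at 14. It makes C5–C1 by an Ireland–Claisen rearrangement at or below room temperature and closes ring A separately.
- Route:
  - Hydroboration of 9 with dicyclohexylborane should give the (E)-alkenyl(dicyclohexyl)borane F1. Buffered H2O2 oxidation of this gives the β-silyloxy aldehyde F2, and Pinnick oxidation (NaClO2, NaH2PO4, 2-methylbut-2-ene) gives the acid F3.
  - EDC/DMAP esterification with 4 gives the allyl ester F4.
  - LDA in THF–DMPU with Me3SiCl at −78 °C gives the (Z)-silyl ketene acetal F5, in which the C6 chain is trans to the allyloxy group.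
  - Warming to room temperature lets F5 rearrange through the same chair to the trimethylsilyl ester F6.
  - LiAlH4 gives the primary alcohol F7, and Dess–Martin oxidation gives aldehyde 13, now isolated.
  - [Rh(nbd)(dppe)]BF4 (5 mol %, activated with H2) in CH2Cl2 at room temperature closes ring A to 14.
- Why it should help: the lower temperature should sharpen the facial bias of C6. The enolate geometry becomes an independent handle on the C5/C1 relationship.

**Step 8.**
- What may go wrong:
  - The hindered cyclopentanone may enolise, followed by loss of the silyloxy group through β-elimination.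
  - The isopropyl reagent may transfer hydride.
  - Face selectivity may be poor.
- The fallback sets out from 14 and comes back at 16. It reverses the order of events and uses an sp2 nucleophile that has no transferable β-hydride.
- Route:
  - Ring-closing metathesis of 14 with the second-generation Grubbs catalyst gives the trans-fused bicyclic ketone F8.
  - Prop-1-en-2-ylmagnesium bromide with CeCl3 at −78 °C should add from the face opposite the angular methyl group to give the isopropenyl carbinol F9.
  - Hydrogenation with RhCl(PPh3)3 and H2 (1 atm) in benzene should saturate only the 1,1-disubstituted alkene and leave the trisubstituted ring alkene, giving 16.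

**Step 9.**
- What may go wrong:
  - Closure onto the 1,1-disubstituted olefin next to the bulky silyl ether may be slow, so that cross metathesis of the allyl arm leads to oligomers.
  - A ruthenium hydride may move the allyl double bond inward and a contracted ring may close.
- The fallback sets out from 15 and comes back at 16. It forms C8=C9 by carbonyl coupling.
- Route:
  - Ozonolysis of both terminal alkenes (O3, CH2Cl2–MeOH, −78 °C; Me2S) gives the keto aldehyde F10.
  - An intramolecular McMurry coupling with low-valent titanium (TiCl3(DME)1.5, Zn(Cu), DME, reflux, slow addition) closes the seven-membered ring to 16.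

**Further compounds**
F1 | step 7 | [(1E,3S)-3-(tert-butyldimethylsilyloxy)-5-methylhexa-1,5-dien-1-yl]dicyclohexylborane | CC(C)(C)[Si](C)(C)O[C@@H](CC(C)=C)/C=C/B(C1CCCCC1)C1CCCCC1
F2 | step 7 | (3S)-3-(tert-butyldimethylsilyloxy)-5-methylhex-5-enal | CC(C)(C)[Si](C)(C)O[C@@H](CC(C)=C)CC=O
F3 | step 7 | (3S)-3-(tert-butyldimethylsilyloxy)-5-methylhex-5-enoic acid | CC(C)(C)[Si](C)(C)O[C@@H](CC(C)=C)CC(=O)O
F4 | step 7 | (2E)-3-methylhexa-2,5-dien-1-yl (3S)-3-(tert-butyldimethylsilyloxy)-5-methylhex-5-enoate | CC(C)(C)[Si](C)(C)O[C@@H](CC(C)=C)CC(=O)OC/C=C(\C)CC=C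
F5 | step 7 | (Z)-trimethylsilyl ketene acetal of F4, C6 chain cis to OSiMe3 | CC(C)(C)[Si](C)(C)O[C@@H](CC(C)=C)/C=C(\O[Si](C)(C)C)OC/C=C(\C)CC=C
F6 | step 7 | trimethylsilyl (2S,3S)-2-[(1S)-1-(tert-butyldimethylsilyloxy)-3-methylbut-3-en-1-yl]-3-ethenyl-3-methylhex-5-enoate | CC(C)(C)[Si](C)(C)O[C@@H](CC(C)=C)[C@@H](C(=O)O[Si](C)(C)C)[C@@](C)(CC=C)C=C
F7 | step 7 | (2R,3S)-2-[(1S)-1-(tert-butyldimethylsilyloxy)-3-methylbut-3-en-1-yl]-3-ethenyl-3-methylhex-5-en-1-ol | CC(C)(C)[Si](C)(C)O[C@@H](CC(C)=C)[C@@H](CO)[C@@](C)(CC=C)C=C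
F8 | step 8 | (3aS,4S,8aR)-4-(tert-butyldimethylsilyloxy)-6,8a-dimethyl-2,3a,4,5,8,8a-hexahydroazulen-3(1H)-one | CC(C)(C)[Si](C)(C)O[C@H]2CC(C)=CC[C@@]3(C)CCC(=O)[C@H]23
F9 | step 8 | (3S,3aS,4S,8aR)-4-(tert-butyldimethylsilyloxy)-6,8a-dimethyl-3-(prop-1-en-2-yl)-1,2,3,3a,4,5,8,8a-octahydroazulen-3-ol | CC(C)(C)[Si](C)(C)O[C@H]2CC(C)=CC[C@@]3(C)CC[C@@](O)(C(C)=C)[C@H]23
F10 | step 9 | 2-{(1R,2S,3R)-2-[(1S)-1-(tert-butyldimethylsilyloxy)-3-oxobutyl]-3-hydroxy-1-methyl-3-(propan-2-yl)cyclopentyl}acetaldehyde | CC(C)(C)[Si](C)(C)O[C@@H](CC(C)=O)[C@@H]1[C@@](C)(CC=O)CC[C@@]1(O)C(C)C
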